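Follow each mole of starting material through the flask and ask what share of it reaches target.

| setting | eta | theta | delta | zeta |
|---|---|---|---|---|
| starting material | 1.00 M | 1.00 M | 1.50 M | 2.00 M |
| coupling partner | 1.00 M | 3.00 M | 1.00 M | 3.00 M |
| time |  |  |  | 22 min |

| run | time / min | [target] / M |
|---|---|---|
| eta run | 3.1 | 0.126 |
| eta run | 6.3 | 0.240 |
| eta run | 9.4 | 0.286 |
| eta run | 13 | 0.293 |
| eta run | 16 | 0.311 |
| eta run | 19 | 0.335 |
| eta run | 22 | 0.342 |
| theta run | 3.1 | 0.219 |
| theta run | 6.3 | 0.324 |
| theta run | 9.4 | 0.407 |
| theta run | 13 | 0.436 |
| theta run | 16 | 0.416 |
| theta run | 19 | 0.424 |
| theta run | 22 | 0.385 |
| delta run | 3.1 | 0.189 |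
| delta run | 6.3 | 0.285 |
| delta run | 9.4 | 0.360 |
| delta run | 13 | 0.398 |
| delta run | 16 | 0.415 |
| delta run | 19 | 0.441 |
| delta run | 22 | 0.451 |

(readings scatter by 0.01 M)

- how the opening rate goes with [coupling partner] round the charge of the eta run: the exponent of the rate at two percent of starting material gone to target
- how the opening rate goes with [starting material] round the charge of the eta run: the exponent of the rate at two percent of starting material gone to target (one fixed amount of target, the same in the runs compared)
- target in the zeta run at 22 min, as a share of the starting material charged

- Overall: starting material + coupling partner -> target.
- Constant volume, constant temperature.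
- Bound and free are read together.
- "The second partner" is coupling partner.
- An order is taken over about fifteen percent of the charge, up and down.

I let the first readings, at 3.1 min, stand in for opening rates. Delta over eta gives 1.50 for a charge of starting material 1.50 times as large, so my order in starting material is 1.00. Theta over eta gives 1.74 for a tripled partner, so my order in coupling partner is 0.503.

At 22 min, though, delta stands at 1.32 times eta, less than its opening ratio. So I suppose two exits: one to target, going with c(starting material), and a loss going with its square. Try 1.00 M as the crossover concentration of eta, the level of starting material at which the two exits run equally fast. On this supposition, the share leaving for target at any level is crossover/(crossover + c(starting material)). Summed from the charge down to nothing, this gives a ceiling: the crossover times the natural logarithm of one plus charge over crossover. The ceiling of delta then stands at 1.32 times that of eta, close to the ratio read, so I keep this trial value.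

On this trial, the ledger of eta runs thus: of 1.00 M charged, 0.693 M is the ceiling for target and 0.307 M is booked to the loss. Target reads 0.342 M at 22 min, and 0.351 M of the ceiling stays unplaced, so this reading of eta is about half of its ceiling.

Scaling the crossover with the target exit gives theta 1.74 M and a ceiling of 0.790 M, of which its reading at 22 min is 0.487, against 0.494 in eta. In zeta, starting material is the limiting reagent (2.00 M against 3.00 M). With theta's crossover, its ceiling is 1.33 M, and theta's fraction gives 0.649 M, which is 32.5 % of the charge.

The forecast gives an order of 0.58 in coupling partner, 0.95 in starting material and 32 % of the charge for zeta, observing that “All runs stall early”.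

The flask gives an order of 0.64 in coupling partner, 1.0 in starting material and 33.4 % of the charge for zeta.

    starting material + coupling partner → target (0.1608 /M/min)
    target + coupling partner → side product (0.05958 /M/min)
    2 starting material → homo dimer (0.03834 /M/min)
    2 coupling partner ⇌ idle reagent dimer, settled at all times (2.610 /M)

The loss I supposed corresponds to the step to homo dimer, as the zeta run shows. With the crossover of 1.74 M, my ledger says that closing this exit raises the target of zeta by the charge over the ceiling, a factor of 1.50, which lifts 33.4 % to 50.2 %. With that step taken away, the zeta run goes from 33.4 % to 55.7 %.

(The earlier runs and the new flask were generated by integration with made-up constants, noise included.)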